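At late times the north run stood still, so I began there, with these flasks and questions.

| flask | solid substrate | free catalyst | remark | time |
|---|---|---|---|---|
| north-east | 0.20 mM | 12 mol% | the very flask that is asked about, followed so far |  |
| north | 0.13 mM | 12 mol% | run made earlier |  |
| flask | 0.20 mM | 12 mol% |  | 1.5 h |

| run | time / min | isomer of the product / % | target / % |
|---|---|---|---|
| north-east | 1.33 | 0.9 | 7.2 |
| north-east | 2.50 | 1.3 | 11.2 |
| north-east | 5.00 | 2.7 | 18.3 |
| north-east | 8.00 | 1.6 | 23.8 |
| north-east | 15.0 | 2.7 | 28.3 |
| north | 8.00 | 3.5 | 33.0 |
| north | 25.0 | 2.4 | 33.3 |
| north | 40.0 | 2.2 | 33.3 |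
| north | 60.0 | 1.9 | 33.3 |
| north | 90.0 | 2.3 | 33.3 |

(scatter of a reading: 0.5 percentage points)

- as a solid, counted per litre of solution: solid substrate
- the analysis behind the earlier runs scatters by 0.5 percentage points, standard deviation
- at the start none of the solid substrate is in solution
- a reading or a percentage of target counts all its forms, free or not

* share of isomer of the product in isomer of the product plus target at 25 s
* share of isomer of the product in isomer of the product plus target at 1.5 h

From 25.0 min to 90.0 min target in the north run read 33.3 %, and isomer of the product averaged 2.20 %. This gave 6.20 % for the stopped share, isomer of the product over isomer plus target once a run stands still. The north-east run had the same loading, 12 mol%, so I committed to this share for it at 1.5 h.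

I had no reading at 25 s. I pooled the north-east readings at 1.33 min and 2.50 min, which gave 10.7 % as my early share.

The weak link was the carry from north to north-east, so I reforged it from north-east readings. Isomer at 8.00 min and 15.0 min averaged 2.15 %. Against target at 15.0 min, 28.3 %, that made 7.06 %. With a scatter of 0.5 percentage points on isomer readings averaging 2.15 %, I could not tell this from 6.20 %, and I kept 6.20 %.

The forecast gave 12.5 % at 25 s and 6.3 % at 1.5 h, saying of the late share “so I expect about the same at 1.5 h”. My early share was lower than its number.

The north-east flask gave 9.16 % at 25 s and 6.97 % at 1.5 h.

    starting material ⇌ target (K = 0.520, k = 0.0470 /s)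
    target + free catalyst ⇌ isomer of the product + free catalyst, rate k2*[free catalyst]*[target] forward; the back reaction follows from the equilibrium constant (K = 22.0, k = 620 /M/s)
    free catalyst → spent catalyst (k = 0.0230 /s)
    solid substrate ⇌ starting material, rate k4*(cs4 - [starting material]) while solid is left; crystals form when [starting material] > cs4 (solubility = 0.110 mM, k = 0.00590 /s)
    free catalyst + target ⇌ idle complex (K = 2300 /M, k = 170 /M/s)

At 1.50 h spent catalyst stood at 100 % of the catalyst charged, and the share of 6.97 % was the same at 15.0 h. That is kinetic control, lower than the 95.7 % of the isomerisation's equilibrium. Applied to the final target, 28.6 %, the stopped share gives 1.89 % of isomer, and the flask held 2.14 %.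

In the neighbour flask, the same recipe with 0.050 mM of solid substrate, the stopped share gives 6.20 % at 1.5 h. The computed share there is 5.75 %.

(All runs are simulated for substances that don't exist, and the scatter is random.)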